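- The 3 questions concerned one flask, charged with blue's [Q] and amber's [X].

| flask | L | Q | X | J | remark | time |
|---|---|---|---|---|---|---|
| amber | 0.80 M | 0.90 M | 8 mM (in portions, 2) | 7.9 mM | run made earlier; portions every 15 min |  |
| teal | 0.80 M | 1.4 M | 8 mM (in portions, 2) | 7.9 mM | run made earlier; portions every 15 min |  |
| blue | 0.80 M | 0.64 M | 16 mM (in portions, 2) | 7.9 mM | run made earlier; portions every 15 min |  |
| flask | 0.80 M | 0.640 M | 8.0 mM (in portions, 2) | 7.9 mM | the portions of X follow each other after 15 min, the first at the start | 40 h |

- amber (time / h: L / %, Z / %): 8.00: 5, 93; 15.0: 0, 100; 25.0: 0, 101; 30.0: 2, 101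
- teal (time / h: L / %, Z / %): 8.00: 1, 99; 15.0: 1, 99; 25.0: 0, 101; 30.0: 0, 99
- blue (time / h: L / %, Z / %): 2.50: 10, 73; 6.00: 8, 81; 15.0: 10, 79; 30.0: 12, 80

(readings scatter by 1.5 percentage points)

- as a solid, counted per litre of solution: Q
- the analysis behind the earlier runs scatters by 1.5 percentage points, standard deviation
- at the start none of Q is in solution

- conversion of L at 40 h
- amount of Z at 40 h, in percent of the L charged
- amount of D at 40 h, in percent of the L charged

- Blue, with Q short of L, read Z 79% and L 10% after 15.0 h, and I took the missing 11.0% as D.
- I took 80.0% as the Q ceiling, charged [Q] over charged [L]: the most Z that the flask's Q can carry at one Q per Z. Blue's own ceiling was 80.0%, against its reading of Z above.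
- My first extreme gave the flask endless time: Z reached the ceiling, with Q as limiting reagent, and the remainder split between L and D as in blue, 10.0% each, for a conversion of 90.0%.
- My second extreme gave it ample Q: I then expected it to follow amber, which had the same [X] and [J] and read Z 93% at 8.00 h.
- The real flask's Z had to lie at or below the lower of these, so the clock was the open point. In powers of ten, 40 h stood 0.699 above amber's reading. Amber's extra Q was worth 0.148 if the rate followed [Q], or 0.296 if it followed [Q] squared, so the time margin was larger than either and I expected the ceiling to be reached.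
- The forecast gave conversion 90%, Z 79% and D 10%, reasoning “even at half blue's rate”; its Z stood a point under my ceiling.
- The flask gave conversion 90.0%, Z 80.0% and D 10.0%.

    G + X + D → X + Z (k = 31.0 M⁻² min⁻¹)
    Q ⇌ G, rate k2*(cs2 - [G]) while solid is left; crystals form when [G] > cs2 (solubility = 0.720 M, k = 0.0100 min⁻¹)
    X + J ⇌ E, settled at all times (K = 1100 M⁻¹)
    L + X ⇌ X + D (K = 1.00, k = 13.0 M⁻¹ min⁻¹)

- By 4.00 h, 1.00 powers of ten ahead of 40 h, the flask had 93% of the turnover of L + X into X + D up to 40 h behind it. At 40.0 h, Z in the flask stood at the ceiling of 80.0%, with Q at 0%.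
- For the neighbour with 0.16 M of Q, the ceiling was 20.0%, leaving 40.0% each for L and D. The computed flask gave Z 20.0%, D 40.0% and conversion 60.0%.

(The runs are simulated with constants of no real substance; scatter was added.)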